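Follow one molecule of starting material through the flask and ask how long it waits at each fork.

| flask | starting material | reagent | protic impurity | free catalyst | second catalyst | time |
|---|---|---|---|---|---|---|
| eta | 0.14 M | 0.140 M | 0.0140 M | 0.14 mM | 1.4 mM | 3.0 d |
| gamma | 0.14 M | 0.140 M | 0.0140 M | 0.14 mM | 1.4 mM | 5.0 d |
| delta | 0.14 M | 0.140 M | 0.0140 M | 0.14 mM | 1.4 mM | 6.0 d |

    starting material + protic impurity → quenched substrate (k1 = 0.98 L mol⁻¹ h⁻¹)
    reagent + second catalyst + intermediate → second catalyst + product (k2 = 61 L² mol⁻² h⁻¹)
    starting material + free catalyst → free catalyst + intermediate (k3 = 1700 L mol⁻¹ h⁻¹)

1. which of these there is most of at the end, counted by the starting material in it, eta (starting material / product / intermediate)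
2. which of these there is most of at the end, counted by the starting material in it, gamma (starting material / product / intermediate)
3. which of these there is most of at the end, counted by the starting material in it, delta (starting material / product / intermediate)
4. how much there is at the end of the one of these that leads, in percent of the starting material charged: eta
5. how much there is at the end of the one of these that leads, in percent of the starting material charged: gamma
6. how much there is at the end of the one of these that leads, in percent of the starting material charged: delta

At its first fork the molecule met either the free catalyst or the protic impurity. At the start the rates stood at 17.3 to one, a share of 0.945 for the free catalyst. But the protic impurity falls as it reacts, while the free catalyst comes back from its step, so that share rises along the way. I let the protic impurity decay exponentially over the exposure to starting material that the first share implies, and that left a fraction f = 0.958 of the charge to go on as intermediate.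

The wait at the next fork came to 3.49 d. This is the pairing time τ, one over the product of the reagent step's constant, the second catalyst and the charge of starting material. I treated the first fork as closed at once, because the free catalyst halves the starting material in 0.121 d, far less than that wait.

The bench rule, pseudo-first-order, holds the reagent at its charge. It gave the intermediate a half-life of 2.42 d and delta 78.7 % product. But that rule needs reagent in large excess, and the ratio b of reagent to starting material charged was 1.00. The reagent therefore fell along with the intermediate, and I used the second-order form, with p the product as a fraction of the charge:

p = f·b·(E − 1) / (f·E − b), with E = exp((f − b)·t/τ)

With f and b both close to one, product passes intermediate near t = τ. The time of eta lies below τ, and the time of gamma lies above it.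

eta: product 44.7 %, intermediate 51.0 %

gamma: product 57.2 %, intermediate 38.6 %

delta: product 61.4 %, intermediate 34.4 %

The forecast's ground was this: “Treat this as two separated stages.” It named intermediate at 52.4 % for eta, product at 56.3 % for gamma and product at 60.7 % for delta. It led with the same species as my reckoning, though its figure for eta stood above mine.

The simulation gave intermediate at 52.5 % for eta, product at 56.3 % for gamma and product at 60.7 % for delta.

Delta had not come to rest at 6.0 d. At 60.0 d, ten times that time and 17.2 pairing times, the line gave 92.2 % product. The run gave 92.1 %, with intermediate down to 3.65 % and reagent down to 7.89 % of its charge. For the forecast's call on delta to fail, the reagent charge had to be scaled by 0.723, where product and intermediate hold the same.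

The neighbour of delta charged with 0.084 M of reagent went past that point. It kept τ and f but had b = 0.600, and the line gave 41.7 % product against 54.1 % intermediate. The run of that neighbour gave 41.2 % product and 54.6 % intermediate.

The rate constants were drawn at random within sensible limits; the run is a simulation.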